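**Plan**

- Numbering and enabling feature: lactone ring O1, C2 (C=O), C3=C4, C5, C6, C7; chain C1'–C6' on C7 (C1' is the carbinol); chain C1''–C5'' on C3. C7 (bearing O1 and CH3) and C1' (OH) are vicinal oxygenated stereocentres, and C6–C5 of the ring can derive from a vinyl group on C7. This is the pattern left when a γ-alkoxy-γ-methylallyl boronate adds through its γ-carbon to an aldehyde.
- Retrosynthetic cuts, in order: O1–C2 (lactone, the only ring), C4–C5 (sp2–sp3 coupling), C7–C1' (allylboration).
- Forward: a nerol-derived C1'–C6' aldehyde and a (Z)-γ-(methoxymethoxy)-γ-methylallyl pinacol boronate are joined at C7–C1'. The vinyl group is hydroborated and coupled with a Z-enol triflate carrying C2–C4 and C1''–C5''. The seven-membered lactone is closed last, then the silyl ethers are removed.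
- Stereochemistry: C7 and C1' both arise in the allylboration (Z-boronate gives the syn relation, the (S)-phosphoric acid the absolute sense). C4'=C5' (Z) comes from nerol, C3''=C4'' (Z) from a Wittig reaction of an α-silyloxy ketone, and the ring olefin C3=C4 from the Z-enol triflate with retention.

Key step: step 6

Remark on the chemistry: racemic but-3-en-2-ol suffices because its stereocentre is erased on metalation; the sense of induction of the phosphoric acid is assumed to be the one known for allyl- and crotylboronates, and the antipodal catalyst would be used if it proved opposite.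

**Route**

Step 1
Reactants: 1 nerol
Product: 2 neryl tert-butyldimethylsilyl ether
Conditions: TBSCl, imidazole, CH2Cl2, 0 °C → rt
Reagents that add atoms: tert-butyldimethylsilyl chloride, CC(C)(C)[Si](C)(C)Cl
Why: Imidazole-promoted silylation of the primary allylic alcohol is routine and leaves both olefins and the Z geometry untouched.

Step 2
Reactants: 2 neryl tert-butyldimethylsilyl ether
Product: 3 6,7-epoxide of 2 (racemic at the oxirane CH)
Conditions: mCPBA (1.0 equiv), CH2Cl2, −20 → 0 °C
Reagents that add atoms: 3-chloroperoxybenzoic acid, O=C(OO)c1cccc(Cl)c1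
Why: Prilezhaev epoxidation should pick the remote trisubstituted olefin because the other one is deactivated by its allylic C–O bond; the new stereocentre forms as a racemate and is destroyed in step 3.

Step 3
Reactants: 3 6,7-epoxide of 2
Product: 5 (4Z)-6-(tert-butyldimethylsilyloxy)-4-methylhex-4-enal, via diol 4 (not isolated)
Conditions: H5IO6, THF/H2O, 0 °C
Reagents that add atoms: none
Why: Acid-catalysed hydration of the epoxide followed by Malaprade glycol cleavage in the same flask should release acetone and the aldehyde, and the short cold exposure is tolerated by the allylic silyl ether.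

Step 4
Reactants: 6 but-3-en-2-ol (racemic)
Product: 7 3-(methoxymethoxy)but-1-ene (racemic)
Conditions: MOMCl, iPr2NEt, CH2Cl2, 0 °C → rt
Reagents that add atoms: chloromethyl methyl ether, COCCl
Why: Alkylation of the secondary alcohol with the α-chloro ether (methoxymethyl ether formation) is standard, and the stereocentre need not be controlled because step 5 erases it.

Step 5
Reactants: 7 3-(methoxymethoxy)but-1-ene; 8 2-isopropoxy-4,4,5,5-tetramethyl-1,3,2-dioxaborolane
Product: 11 2-[(2Z)-3-(methoxymethoxy)but-2-en-1-yl]-4,4,5,5-tetramethyl-1,3,2-dioxaborolane, via allyllithium 9 (not isolated), via lithium borate 10 (not isolated)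
Conditions: sBuLi, TMEDA, THF, −78 °C; then 8, −78 °C; sat. aq. NH4Cl, −78 °C → rt
Reagents that add atoms: none
Why: Metalation–borylation of an allyl ether: deprotonation α to oxygen should give an alkoxyallyllithium held in the Z form by internal O–Li coordination, and the borate is taken up at the unhindered CH2 terminus, so the only stereochemical element created is the olefin geometry (oxygen cis to CH2B).

Step 6
Reactants: 5 (4Z)-6-(tert-butyldimethylsilyloxy)-4-methylhex-4-enal; 11 2-[(2Z)-3-(methoxymethoxy)but-2-en-1-yl]-4,4,5,5-tetramethyl-1,3,2-dioxaborolane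
Product: 13 (3R,4R,7Z)-9-(tert-butyldimethylsilyloxy)-3-(methoxymethoxy)-3,7-dimethylnona-1,7-dien-4-ol, via boric ester 12 (not isolated)
Conditions: (S)-3,3'-bis(2,4,6-triisopropylphenyl)-1,1'-binaphthyl-2,2'-diyl hydrogen phosphate (10 mol %), 4 Å MS, toluene, −30 °C; then H2O
Reagents that add atoms: none
Why: Proposed new method: the phosphoric acid is expected to hydrogen-bond to a pinacol oxygen of 11 (its phosphoryl oxygen contacting the formyl hydrogen) while boron binds the carbonyl oxygen of 5 and the γ-carbon of 11 attacks the carbonyl carbon through a closed six-membered chair with allylic transposition, giving boric ester 12, which is hydrolysed on work-up. The closest known reactions are chiral phosphoric acid-catalysed allyl- and crotylborations of aldehydes with pinacol boronates and uncatalysed additions of (Z)-γ-alkoxyallylboronates that give syn-diol monoethers; a γ-alkoxy-γ-methyl reagent under this catalysis is the untested combination. No ring is closed; the only ring is that of the transition state. C7 is set relative to C1' by the Z geometry of 11, which places the methoxymethoxy group axial, the methyl group equatorial and the aldehyde chain equatorial, so the new hydroxyl and the ether oxygen come out syn, that is (7R*,1'R*). C1' is set by the catalyst: (R)-catalysts of this class send allylboronates to the Re face of aldehydes, so the (S)-enantiomer should give the Si-face attack that corresponds to 1'R and, through the chair, 7R. The step needs γ-regioselectivity, which the cyclic mechanism imposes, and diastereo- and enantioselectivity, which rest on the geometric purity of 11, on the low temperature that suppresses the uncatalysed pathway and on the unbranched, non-coordinating nature of aldehyde 5.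

Step 7
Reactants: 13 (3R,4R,7Z)-9-(tert-butyldimethylsilyloxy)-3-(methoxymethoxy)-3,7-dimethylnona-1,7-dien-4-ol
Product: 14 (3R,4R,7Z)-4,9-bis(tert-butyldimethylsilyloxy)-3-(methoxymethoxy)-3,7-dimethylnona-1,7-diene
Conditions: TBSOTf, 2,6-lutidine, CH2Cl2, −78 → 0 °C
Reagents that add atoms: tert-butyldimethylsilyl trifluoromethanesulfonate, CC(C)(C)[Si](C)(C)OS(=O)(=O)C(F)(F)F
Why: The silyl triflate with a hindered pyridine base should silylate the hindered secondary C1' hydroxyl (silyl ether formation) without touching the acetal or the primary silyl ether, and no stereocentre is affected.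

Step 8
Reactants: 15 (4-carboxybutyl)triphenylphosphonium bromide; 16 1-(tert-butyldimethylsilyloxy)propan-2-one
Product: 18 (5Z)-7-(tert-butyldimethylsilyloxy)-6-methylhept-5-enoic acid, via ylide 17 (not isolated)
Conditions: NaN(SiMe3)2 (2.1 equiv), THF, 0 °C; then 16, −78 °C → rt; 1 M HCl to pH 4, 0 °C
Reagents that add atoms: none
Why: Wittig olefination of an α-silyloxy ketone with a non-stabilised ylide, a combination known to place the oxygenated carbon cis to the incoming chain, should set the Z geometry of C3''=C4''.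

Step 9
Reactants: 18 (5Z)-7-(tert-butyldimethylsilyloxy)-6-methylhept-5-enoic acid
Product: 19 methyl (5Z)-7-(tert-butyldimethylsilyloxy)-6-methylhept-5-enoate
Conditions: MeI, K2CO3, DMF, rt
Reagents that add atoms: iodomethane, CI
Why: O-Alkylation of the carboxylate with iodomethane (SN2 esterification) is mild enough for the allylic silyl ether and the Z olefin.

Step 10
Reactants: 19 methyl (5Z)-7-(tert-butyldimethylsilyloxy)-6-methylhept-5-enoate
Product: 21 methyl (5Z)-7-(tert-butyldimethylsilyloxy)-2-formyl-6-methylhept-5-enoate (racemic at C2 and largely enolised), via ester enolate 20 (not isolated)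
Conditions: LiN(iPr)2, THF, −78 °C; then HCO2Me, −78 → −20 °C; AcOH
Reagents that add atoms: methyl formate, COC=O
Why: Crossed Claisen condensation of the lithium ester enolate with a formate that cannot enolise should give the β-oxo ester, whose C2 stereocentre is of no consequence because C2 becomes sp2 in step 11.

Step 11
Reactants: 21 methyl (5Z)-7-(tert-butyldimethylsilyloxy)-2-formyl-6-methylhept-5-enoate
Product: 23 methyl (2Z,5Z)-7-(tert-butyldimethylsilyloxy)-6-methyl-2-{[(trifluoromethylsulfonyl)oxy]methylidene}hept-5-enoate (triflate cis to the ester), via lithium chelate 22 (not isolated)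
Conditions: LiN(SiMe3)2, toluene, −78 °C; then Tf2O, −78 → 0 °C
Reagents that add atoms: trifluoromethanesulfonic anhydride, O=S(=O)(OS(=O)(=O)C(F)(F)F)C(F)(F)F
Why: O-Sulfonylation of the lithium enolate, in which lithium bridges the enolate oxygen and the ester carbonyl, should fix the triflate cis to the ester (stereoselective enol triflate formation from a β-dicarbonyl chelate).

Step 12
Reactants: 14 (3R,4R,7Z)-4,9-bis(tert-butyldimethylsilyloxy)-3-(methoxymethoxy)-3,7-dimethylnona-1,7-diene; 23 methyl (2Z,5Z)-7-(tert-butyldimethylsilyloxy)-6-methyl-2-{[(trifluoromethylsulfonyl)oxy]methylidene}hept-5-enoate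
Product: 25 methyl (2Z,6R,7R,10Z)-7,12-bis(tert-butyldimethylsilyloxy)-2-[(3Z)-5-(tert-butyldimethylsilyloxy)-4-methylpent-3-en-1-yl]-6-(methoxymethoxy)-6,10-dimethyldodeca-2,10-dienoate, via alkylborane 24 (not isolated)
Conditions: 9-BBN, THF, 0 °C → rt; then 23, PdCl2(dppf) (5 mol %), AsPh3, K3PO4, DMF/THF/H2O, rt → 40 °C
Reagents that add atoms: none
Why: Anti-Markovnikov hydroboration of the only monosubstituted olefin by the bulky borane followed by B-alkyl Suzuki–Miyaura coupling should form C5–C4 with retention of the enol triflate geometry, so the ester ends up cis to C5 as the lactone ring requires.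

Step 13
Reactants: 25 methyl (2Z,6R,7R,10Z)-7,12-bis(tert-butyldimethylsilyloxy)-2-[(3Z)-5-(tert-butyldimethylsilyloxy)-4-methylpent-3-en-1-yl]-6-(methoxymethoxy)-6,10-dimethyldodeca-2,10-dienoate
Product: 27 methyl (2Z,6R,7R,10Z)-7,12-bis(tert-butyldimethylsilyloxy)-2-[(3Z)-5-(tert-butyldimethylsilyloxy)-4-methylpent-3-en-1-yl]-6-hydroxy-6,10-dimethyldodeca-2,10-dienoate, via bromomethyl ether 26 (not isolated)
Conditions: Me2BBr, CH2Cl2, −78 °C; then sat. aq. NaHCO3/THF, −78 °C → rt
Reagents that add atoms: none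
Why: Lewis acid cleavage of the acetal (boron on the methoxy oxygen, bromide on the methylene carbon, hydrolysis of the bromomethyl ether on work-up) should free the tertiary hydroxyl at −78 °C without breaking the C7–O bond, so C7 keeps its configuration and the silyl ethers and the ester persist.

Step 14
Reactants: 27 methyl (2Z,6R,7R,10Z)-7,12-bis(tert-butyldimethylsilyloxy)-2-[(3Z)-5-(tert-butyldimethylsilyloxy)-4-methylpent-3-en-1-yl]-6-hydroxy-6,10-dimethyldodeca-2,10-dienoate
Product: 28 (2Z,6R,7R,10Z)-7,12-bis(tert-butyldimethylsilyloxy)-2-[(3Z)-5-(tert-butyldimethylsilyloxy)-4-methylpent-3-en-1-yl]-6-hydroxy-6,10-dimethyldodeca-2,10-dienoic acid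
Conditions: LiOH, THF/MeOH/H2O, rt → 40 °C; then 1 M HCl to pH 4, 0 °C
Reagents that add atoms: lithium hydroxide, [Li+].[OH-]
Why: Saponification of the methyl ester with hydroxide should leave the silyl ethers intact and cannot change the olefin geometries or the stereocentres.

Step 15
Reactants: 28 (2Z,6R,7R,10Z)-7,12-bis(tert-butyldimethylsilyloxy)-2-[(3Z)-5-(tert-butyldimethylsilyloxy)-4-methylpent-3-en-1-yl]-6-hydroxy-6,10-dimethyldodeca-2,10-dienoic acid
Product: 30 (7R)-7-[(1R,4Z)-1,6-bis(tert-butyldimethylsilyloxy)-4-methylhex-4-en-1-yl]-3-[(3Z)-5-(tert-butyldimethylsilyloxy)-4-methylpent-3-en-1-yl]-7-methyl-6,7-dihydro-5H-oxepin-2-one, via mixed anhydride 29 (not isolated)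
Conditions: 2,4,6-trichlorobenzoyl chloride, Et3N, THF, rt; then DMAP, toluene, 80 °C, high dilution
Reagents that add atoms: none
Why: Yamaguchi lactonisation (mixed anhydride, then acyl transfer through the acylpyridinium to the C7 hydroxyl, 7-exo-trig) should be favoured by the cis olefin and the fully substituted C7, while the silyl ether on C1' excludes the eight-membered alternative and the C7–O bond is not broken.

Step 16
Reactants: 30 (7R)-7-[(1R,4Z)-1,6-bis(tert-butyldimethylsilyloxy)-4-methylhex-4-en-1-yl]-3-[(3Z)-5-(tert-butyldimethylsilyloxy)-4-methylpent-3-en-1-yl]-7-methyl-6,7-dihydro-5H-oxepin-2-one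
Product: 31 CNP0139192.1, (7R)-7-[(1R,4Z)-1,6-dihydroxy-4-methylhex-4-en-1-yl]-3-[(3Z)-5-hydroxy-4-methylpent-3-en-1-yl]-7-methyl-6,7-dihydro-5H-oxepin-2-one
Conditions: HF·pyridine, pyridine, THF, 0 °C → rt
Reagents that add atoms: none
Why: Fluoride-mediated cleavage of the three silyl ethers under buffered, non-basic conditions (desilylation) should spare the unsaturated lactone and the allylic alcohols and touches no stereocentre.

**Compound list**

1 | nerol | CC(C)=CCC/C(C)=C\CO | starting material
2 | neryl tert-butyldimethylsilyl ether | CC(C)=CCC/C(C)=C\CO[Si](C)(C)C(C)(C)C | intermediate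
3 | 6,7-epoxide of 2 (racemic) | CC1(C)OC1CC/C(C)=C\CO[Si](C)(C)C(C)(C)C | intermediate
4 | (6Z)-8-(tert-butyldimethylsilyloxy)-2,6-dimethyloct-6-ene-2,3-diol (racemic) | CC(C)(O)C(O)CC/C(C)=C\CO[Si](C)(C)C(C)(C)C | intermediate (not isolated)
5 | (4Z)-6-(tert-butyldimethylsilyloxy)-4-methylhex-4-enal | O=CCC/C(C)=C\CO[Si](C)(C)C(C)(C)C | intermediate
6 | but-3-en-2-ol (racemic) | C=CC(C)O | starting material
7 | 3-(methoxymethoxy)but-1-ene (racemic) | C=CC(C)OCOC | intermediate
8 | 2-isopropoxy-4,4,5,5-tetramethyl-1,3,2-dioxaborolane | CC(C)OB1OC(C)(C)C(C)(C)O1 | starting material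
9 | [(2Z)-3-(methoxymethoxy)but-2-en-1-yl]lithium (chelated alkoxyallyllithium) | COCO/C(C)=C\C[Li] | intermediate (not isolated)
10 | lithium isopropoxy[(2Z)-3-(methoxymethoxy)but-2-en-1-yl](pinacolato)borate | [Li+].COCO/C(C)=C\C[B-]1(OC(C)C)OC(C)(C)C(C)(C)O1 | intermediate (not isolated)
11 | 2-[(2Z)-3-(methoxymethoxy)but-2-en-1-yl]-4,4,5,5-tetramethyl-1,3,2-dioxaborolane | COCO/C(C)=C\CB1OC(C)(C)C(C)(C)O1 | intermediate
12 | O-(pinacolatoboryl) derivative of 13 | C=C[C@](C)([C@H](OB1OC(C)(C)C(C)(C)O1)CC/C(C)=C\CO[Si](C)(C)C(C)(C)C)OCOC | intermediate (not isolated)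
13 | (3R,4R,7Z)-9-(tert-butyldimethylsilyloxy)-3-(methoxymethoxy)-3,7-dimethylnona-1,7-dien-4-ol | C=C[C@](C)([C@H](O)CC/C(C)=C\CO[Si](C)(C)C(C)(C)C)OCOC | intermediate
14 | (3R,4R,7Z)-4,9-bis(tert-butyldimethylsilyloxy)-3-(methoxymethoxy)-3,7-dimethylnona-1,7-diene | C=C[C@](C)([C@H](O[Si](C)(C)C(C)(C)C)CC/C(C)=C\CO[Si](C)(C)C(C)(C)C)OCOC | intermediate
15 | (4-carboxybutyl)triphenylphosphonium bromide | [Br-].OC(=O)CCCC[P+](c1ccccc1)(c1ccccc1)c1ccccc1 | starting material
16 | 1-(tert-butyldimethylsilyloxy)propan-2-one | CC(=O)CO[Si](C)(C)C(C)(C)C | starting material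
17 | sodium 5-(triphenylphosphoranylidene)pentanoate | [Na+].[O-]C(=O)CCCC=P(c1ccccc1)(c1ccccc1)c1ccccc1 | intermediate (not isolated)
18 | (5Z)-7-(tert-butyldimethylsilyloxy)-6-methylhept-5-enoic acid | C/C(=C/CCCC(=O)O)CO[Si](C)(C)C(C)(C)C | intermediate
19 | methyl (5Z)-7-(tert-butyldimethylsilyloxy)-6-methylhept-5-enoate | C/C(=C/CCCC(=O)OC)CO[Si](C)(C)C(C)(C)C | intermediate
20 | lithium enolate of 19 | [Li+].[O-]C(OC)=CCC/C=C(/C)CO[Si](C)(C)C(C)(C)C | intermediate (not isolated)
21 | methyl (5Z)-7-(tert-butyldimethylsilyloxy)-2-formyl-6-methylhept-5-enoate (racemic at C2) | C/C(=C/CCC(C=O)C(=O)OC)CO[Si](C)(C)C(C)(C)C | intermediate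
22 | lithium (Z)-enolate of 21 (chelate) | [Li+].[O-]/C=C(/CC/C=C(/C)CO[Si](C)(C)C(C)(C)C)C(=O)OC | intermediate (not isolated)
23 | methyl (2Z,5Z)-7-(tert-butyldimethylsilyloxy)-6-methyl-2-{[(trifluoromethylsulfonyl)oxy]methylidene}hept-5-enoate | C/C(=C/CC/C(=C/OS(=O)(=O)C(F)(F)F)C(=O)OC)CO[Si](C)(C)C(C)(C)C | intermediate
24 | B-alkyl-9-borabicyclo[3.3.1]nonane from 14 (boron on C5) | B1(CC[C@](C)([C@H](O[Si](C)(C)C(C)(C)C)CC/C(C)=C\CO[Si](C)(C)C(C)(C)C)OCOC)C2CCCC1CCC2 | intermediate (not isolated)
25 | methyl (2Z,6R,7R,10Z)-7,12-bis(tert-butyldimethylsilyloxy)-2-[(3Z)-5-(tert-butyldimethylsilyloxy)-4-methylpent-3-en-1-yl]-6-(methoxymethoxy)-6,10-dimethyldodeca-2,10-dienoate | C/C(=C/CC/C(=C/CC[C@](C)([C@H](O[Si](C)(C)C(C)(C)C)CC/C(C)=C\CO[Si](C)(C)C(C)(C)C)OCOC)C(=O)OC)CO[Si](C)(C)C(C)(C)C | intermediate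
26 | C7 bromomethyl ether from 25 | C/C(=C/CC/C(=C/CC[C@](C)([C@H](O[Si](C)(C)C(C)(C)C)CC/C(C)=C\CO[Si](C)(C)C(C)(C)C)OCBr)C(=O)OC)CO[Si](C)(C)C(C)(C)C | intermediate (not isolated)
27 | methyl (2Z,6R,7R,10Z)-7,12-bis(tert-butyldimethylsilyloxy)-2-[(3Z)-5-(tert-butyldimethylsilyloxy)-4-methylpent-3-en-1-yl]-6-hydroxy-6,10-dimethyldodeca-2,10-dienoate | C/C(=C/CC/C(=C/CC[C@](C)([C@H](O[Si](C)(C)C(C)(C)C)CC/C(C)=C\CO[Si](C)(C)C(C)(C)C)O)C(=O)OC)CO[Si](C)(C)C(C)(C)C | intermediate
28 | (2Z,6R,7R,10Z)-7,12-bis(tert-butyldimethylsilyloxy)-2-[(3Z)-5-(tert-butyldimethylsilyloxy)-4-methylpent-3-en-1-yl]-6-hydroxy-6,10-dimethyldodeca-2,10-dienoic acid | C/C(=C/CC/C(=C/CC[C@](C)([C@H](O[Si](C)(C)C(C)(C)C)CC/C(C)=C\CO[Si](C)(C)C(C)(C)C)O)C(=O)O)CO[Si](C)(C)C(C)(C)C | intermediate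
29 | mixed anhydride of 28 with 2,4,6-trichlorobenzoic acid | C/C(=C/CC/C(=C/CC[C@](C)([C@H](O[Si](C)(C)C(C)(C)C)CC/C(C)=C\CO[Si](C)(C)C(C)(C)C)O)C(=O)OC(=O)c1c(Cl)cc(Cl)cc1Cl)CO[Si](C)(C)C(C)(C)C | intermediate (not isolated)
30 | (7R)-7-[(1R,4Z)-1,6-bis(tert-butyldimethylsilyloxy)-4-methylhex-4-en-1-yl]-3-[(3Z)-5-(tert-butyldimethylsilyloxy)-4-methylpent-3-en-1-yl]-7-methyl-6,7-dihydro-5H-oxepin-2-one | C/C(=C/CCC1=CCC[C@](C)([C@H](O[Si](C)(C)C(C)(C)C)CC/C(C)=C\CO[Si](C)(C)C(C)(C)C)OC1=O)CO[Si](C)(C)C(C)(C)C | intermediate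
31 | CNP0139192.1, (7R)-7-[(1R,4Z)-1,6-dihydroxy-4-methylhex-4-en-1-yl]-3-[(3Z)-5-hydroxy-4-methylpent-3-en-1-yl]-7-methyl-6,7-dihydro-5H-oxepin-2-one | C/C(=C/CCC1=CCC[C@](C)([C@H](O)CC/C(C)=C\CO)OC1=O)CO | target

**Step count**

Total: 16 steps. Longest linear sequence: 10 steps (steps 1, 2, 3, 6, 7, 12, 13, 14, 15, 16, from nerol).

**Steps most likely to fail**

1. Step 6 (the allylboration). The γ,γ-disubstituted boronate may react too slowly under the acid catalyst, so that the uncatalysed racemic pathway or acid-induced breakdown of the enol ether reagent takes over, and the facial preference may be weaker than for simple allylboronates. The fallback uses known reactions only, sets out from 5 and comes back at 27.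
   - Still–Gennari olefination of 5 with methyl 2-[bis(2,2,2-trifluoroethoxy)phosphoryl]propanoate (KN(SiMe3)2, 18-crown-6, THF, −78 °C) would give methyl (2Z,6Z)-8-(tert-butyldimethylsilyloxy)-2,6-dimethylocta-2,6-dienoate F1.
   - Reduction with iBu2AlH would give (2Z,6Z)-8-(tert-butyldimethylsilyloxy)-2,6-dimethylocta-2,6-dien-1-ol F2.
   - Sharpless asymmetric epoxidation with Ti(OiPr)4, L-(+)-diethyl tartrate and tBuOOH would give [(2S,3R)-3-[(3Z)-5-(tert-butyldimethylsilyloxy)-3-methylpent-3-en-1-yl]-2-methyloxiran-2-yl]methanol F3.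
   - Dimethylsulfonium methylide (Me3SI, nBuLi, THF) would trigger a Payne rearrangement (inversion at C7), open the terminal epoxide at its CH2 and eliminate dimethyl sulfide, giving (3R,4R,7Z)-9-(tert-butyldimethylsilyloxy)-3,7-dimethylnona-1,7-diene-3,4-diol F4 with the syn (7R,1'R) arrangement.
   - TBSCl and imidazole would silylate only the secondary hydroxyl to (3R,4R,7Z)-4,9-bis(tert-butyldimethylsilyloxy)-3,7-dimethylnona-1,7-dien-3-ol F5.
   - F5 would be taken through the conditions of step 12 with 23 (one extra equivalent of 9-BBN for the free hydroxyl) to reach 27.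

2. Step 5 (the boronate). Deprotonation at the substituted allylic carbon may be slow, leaving room for addition of sBuLi to the olefin or Wittig rearrangement of the anion. The fallback avoids the C–H deprotonation: it keeps 8, replaces 7 by a stannane made from commercial but-3-yn-2-ol (the alkyne counterpart of 6), and comes back at 9.
   - But-3-yn-2-ol would be protected with MOMCl and iPr2NEt as 3-(methoxymethoxy)but-1-yne F6.
   - KOtBu would isomerise it to 3-(methoxymethoxy)buta-1,2-diene F7.
   - Hydrostannation with Bu3SnH and Pd(PPh3)4 should place tin on the CH2 terminus to give tributyl[3-(methoxymethoxy)but-2-en-1-yl]stannane F8, whose olefin geometry is of no consequence.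
   - Tin–lithium exchange with nBuLi (THF, −78 °C) would deliver the same chelated allyllithium 9, which is borylated with 8 as in step 5.

3. Step 15 (the lactonisation). Acylation of the hindered tertiary hydroxyl may be slow, so that the activated Z-enoate isomerises or oligomerises, or the hydroxyl adds in conjugate fashion to give a five-membered ether. The fallback forms the O1–C2 bond first and closes the ring at C3=C4; it sets out from 14 and 19 and comes back at 30.
   - Me2BBr on 14 would give the tertiary alcohol F5 described above.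
   - Ester 19 would be brominated (LiN(iPr)2, then CBr4) to methyl (5Z)-2-bromo-7-(tert-butyldimethylsilyloxy)-6-methylhept-5-enoate F9.
   - Arbuzov reaction with P(OEt)3 would give methyl (5Z)-7-(tert-butyldimethylsilyloxy)-2-(diethoxyphosphoryl)-6-methylhept-5-enoate F10, and LiOH would give the corresponding acid F11.
   - DCC would join F11 and F5 through the phosphonoketene, which acylates even tertiary alcohols, to give phosphonoacetate ester F12.
   - Linear hydroformylation of the vinyl group (Rh(acac)(CO)2, Xantphos, CO/H2, toluene) would give the C4 aldehyde F13.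
   - An intramolecular Horner–Wadsworth–Emmons reaction (LiCl, iPr2NEt, MeCN, high dilution) would close the seven-membered ring to 30, the cis ring olefin being enforced by the ring.

Further compounds
F1 | step 6 | methyl (2Z,6Z)-8-(tert-butyldimethylsilyloxy)-2,6-dimethylocta-2,6-dienoate | COC(=O)/C(C)=C\CC/C(C)=C\CO[Si](C)(C)C(C)(C)C
F2 | step 6 | (2Z,6Z)-8-(tert-butyldimethylsilyloxy)-2,6-dimethylocta-2,6-dien-1-ol | OC/C(C)=C\CC/C(C)=C\CO[Si](C)(C)C(C)(C)C
F3 | step 6 | [(2S,3R)-3-[(3Z)-5-(tert-butyldimethylsilyloxy)-3-methylpent-3-en-1-yl]-2-methyloxiran-2-yl]methanol | OC[C@]1(C)O[C@@H]1CC/C(C)=C\CO[Si](C)(C)C(C)(C)C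
F4 | step 6 | (3R,4R,7Z)-9-(tert-butyldimethylsilyloxy)-3,7-dimethylnona-1,7-diene-3,4-diol | C=C[C@](C)([C@H](O)CC/C(C)=C\CO[Si](C)(C)C(C)(C)C)O
F5 | step 6 | (3R,4R,7Z)-4,9-bis(tert-butyldimethylsilyloxy)-3,7-dimethylnona-1,7-dien-3-ol | C=C[C@](C)([C@H](O[Si](C)(C)C(C)(C)C)CC/C(C)=C\CO[Si](C)(C)C(C)(C)C)O
F6 | step 5 | 3-(methoxymethoxy)but-1-yne | C#CC(C)OCOC
F7 | step 5 | 3-(methoxymethoxy)buta-1,2-diene | C=C=C(C)OCOC
F8 | step 5 | tributyl[3-(methoxymethoxy)but-2-en-1-yl]stannane | CCCC[Sn](CCCC)(CCCC)CC=C(C)OCOC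
F9 | step 15 | methyl (5Z)-2-bromo-7-(tert-butyldimethylsilyloxy)-6-methylhept-5-enoate | C/C(=C/CCC(Br)C(=O)OC)CO[Si](C)(C)C(C)(C)C
F10 | step 15 | methyl (5Z)-7-(tert-butyldimethylsilyloxy)-2-(diethoxyphosphoryl)-6-methylhept-5-enoate | C/C(=C/CCC(C(=O)OC)P(=O)(OCC)OCC)CO[Si](C)(C)C(C)(C)C
F11 | step 15 | (5Z)-7-(tert-butyldimethylsilyloxy)-2-(diethoxyphosphoryl)-6-methylhept-5-enoic acid | C/C(=C/CCC(C(=O)O)P(=O)(OCC)OCC)CO[Si](C)(C)C(C)(C)C
F12 | step 15 | ester of F5 with F11 | C=C[C@](C)([C@H](O[Si](C)(C)C(C)(C)C)CC/C(C)=C\CO[Si](C)(C)C(C)(C)C)OC(=O)C(CC/C=C(/C)CO[Si](C)(C)C(C)(C)C)P(=O)(OCC)OCC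
F13 | step 15 | C4 aldehyde from hydroformylation of F12 | O=CCC[C@](C)([C@H](O[Si](C)(C)C(C)(C)C)CC/C(C)=C\CO[Si](C)(C)C(C)(C)C)OC(=O)C(CC/C=C(/C)CO[Si](C)(C)C(C)(C)C)P(=O)(OCC)OCC
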